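**Remarks on the chemistry.** The target is achiral. Cyclobutenone 16 is used as the racemate because its only stereocentre becomes sp2 in step 11. In the names below, "ArO–" stands for the aryloxy group of phenol 9, that is the nonamethylated ABCD tetramer bound through the oxygen on C2 of ring D.

## Analysis of the target

The target 25 (C30H22O16) is a linear phlorotannin of the fuhalol type. Five benzene rings, lettered A (2,4,6-trihydroxyphenoxy end) to E (3,4,5-trihydroxyphenyl end), are joined by four diaryl ether oxygens and carry twelve free phenolic hydroxyls. Each ring is numbered so that C1, C2 and C3 bear the three adjacent oxygens and C5 the isolated one; every ether oxygen then runs from the crowded C2 of one ring (between two oxygenated carbons) to the open C5 of the next (between two C–H groups). There is no stereocentre, so the problem is one of connectivity, regiochemistry and protecting groups only. The free compound is a very electron-rich polyphenol, and the pyrogallol ring E in particular is oxidised by air, fastest in base, so the hydroxyls must stay masked until the last step and the unmasking must leave the four diaryl ether bonds intact. The difficulty is to form four ether bonds at di-ortho-oxygenated carbons of rings that carry no activating group for nucleophilic aromatic substitution, under a protecting-group scheme that survives base, organolithium reagents and heat. The strategy rests on ring E: C5 carries the ether oxygen between C4–H and C6–H, and C1, C2 and C3 carry oxygen. This is the pattern that results when an oxygen-substituted alkyne (C5, C6) is joined to a four-carbon vinylketene (C1 to C4) with oxygen on C2 and C3, so the D–O–E bond can be made as an O–C(sp) bond and ring E grown onto it.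

## Retrosynthetic reasoning

**25 to 24.** Only O–alkyl bonds are cut: ten O–CH3 bonds and one O–CH2CH3 bond of 24. Methyl ethers are chosen because they survive copper catalysis, hydrogenolysis, an alkyllithium at low temperature and heating in toluene. The single ethyl ether is what the ring E synthesis delivers, and it falls under the same Lewis-acid dealkylation. Diaryl ether C(sp2)–O bonds are inert to this reagent class, so one operation should unmask all twelve hydroxyls.

**24 to 19 and 16.** Ring E is cut at C1–C6 and C4–C5. That leaves a two-carbon fragment (C5, C6), the terminal ynol ether 19, and a four-carbon fragment (C1 to C4), the vinylketene latent in cyclobutenone 16. The cut is placed here because C5 sits between two C–H groups and carries the only oxygen that links to the rest of the molecule. The most hindered aryl–O bond of the sequence, from C2 of ring D, then never has to be made by arylation of the largest phenol. The forward reaction has to bond the unsubstituted alkyne carbon to the ketene carbonyl carbon, so that the aryloxy group ends meta to the new hydroxyl.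

**16 to 13 and 14.** The four-membered ring is cut into a ketene two-carbon unit from acid chloride 13 and the alkyne 14. The same ketene–ynol ether polarity that controls the key step places ethoxy on C3 and methoxy on C4 of 16. These become the C3 and C2 oxygens of ring E.

**19 to 12 to 9 and 10.** The ethynyl group is traced to the dichlorovinyl ether 12, and 12 to phenol 9 and trichloroethylene 10. The O–C bond is formed by addition of a phenoxide to a linear sp carbon, which is indifferent to the two ortho methoxy groups on ring D. Two equivalents of an alkyllithium then convert the dichlorovinyl group into the alkyne.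

**9 to 7, 7 to 5, 5 to 3, each with 2.** The three remaining ether bonds are cut on the C5 side, between the oxygen and the carbon flanked by two C–H groups. The electrophile is therefore always the unhindered bromide 2, and the steric load lies only on the phenoxide oxygen, which copper-catalysed coupling tolerates. Cutting on the C2 side would need a halide between two methoxy groups. The benzyl ether in 2 masks the next phenol and is removed by hydrogenolysis after each coupling, so the same two operations are repeated from 3 through 4, 5, 6, 7 and 8 to 9.

**2 to 1.** Bromide 2 comes from commercial bromophenol 1 by O-benzylation.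

## Alternatives that were turned down

**Alternative 1:** The eight hydroxyls on C1 and C3 of rings A to D are traced back to formyl groups. The tetrabenzyl ether A1 would arise from the octa-aldehyde A2 by eight peracid oxidations of the Dakin/Baeyer–Villiger type, followed by methanolysis of the aryl formates. Hydrogenolysis would then give the target.
- For: two formyl groups flank every C2 in A2, so a C2 fluoride would be doubly activated and the crowded C2–O bonds could be made by metal-free nucleophilic aromatic substitution. The final deprotection is neutral hydrogenolysis, which is gentler on the oxidation-prone product than Lewis-acid dealkylation. On that point this alternative is stronger.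
- Against: each ring of A2 carries two electron-withdrawing formyl groups. Each formyl group has only one ortho oxygen donor, a diaryl ether oxygen shared between two rings, and the C5 oxygen is meta to it. Aryl migration in the peracid adduct is therefore poorly assisted, hydride migration to carboxylic acids competes, and the right outcome is needed eight times in one molecule. Phenols freed early stay exposed to peracid and can be oxidised to quinones.
- Comparison: the chosen strategy brings every oxygen in at the phenol oxidation level from commercial building blocks, and performs a single isomerising bond construction on the full skeleton instead of eight oxidations.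

**Alternative 2:** Ring C is the hub. The cyclopentadienylruthenium complex A4 of 2,5-dichloro-1,3-dimethoxybenzene would be attacked first at C5 by the AB phenol A5 (identical with 5 of the route below) and then at C2 by the DE phenol A6. This gives the complexed dodecamethyl ether A3, which is decomplexed by photolysis and demethylated.
- For: the metal cation makes chloride displacement easy even on this electron-rich ring. The assembly is convergent (2 + 1 + 2) and its longest linear sequence is clearly shorter than that of the chosen route. On step economy it is the stronger plan.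
- Against: the second displacement takes place at C2 between two methoxy groups, on a ring that the first aryloxy group, para to C2, has already made less electrophilic. Displacement of a methoxy group at C1 or C3 can compete. A stoichiometric amount of a ruthenium complex and a photolysis step are needed, and the twelvefold demethylation remains.
- Comparison: the chosen strategy forms every intermolecular C–O bond at an unhindered carbon, needs no stoichiometric precious metal, and builds the last ring in a reagent-free thermal step.

**Alternative 3:** Ring A is built last, by base-induced Claisen-type cyclisation of the keto ester A8, a methyl 6-aryloxy-3,3-dimethoxy-5-oxohexanoate carrying the BCDE tetramer. The enolate carbon bearing the aryloxy group attacks the ester to give the cyclohexane-1,3-dione A7, which would aromatise by loss of methanol.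
- For: the ring closure is simple ionic chemistry at low temperature, and only one six-membered mode is open, so it poses no regiochemical question. In this respect it is more predictable than a pericyclic cascade.
- Against: the side chain of A8 is not commercial and needs several steps. Its ketal lies beta to the ketone, so enolisation towards C4 leads to elimination of methoxide instead of cyclisation. Three ether couplings are still needed for the BCDE part. A7 needs a separate aromatisation, and the dealkylation remains.
- Comparison: the chosen strategy takes both ring-forming partners from commercial materials in one and two steps respectively, and delivers ring E already aromatic with the full 1,2,3,5 oxygen pattern.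

Key step: step 11

## Route

Step 1
Reactants: 1 4-bromo-2,6-dimethoxyphenol
Product: 2 2-(benzyloxy)-5-bromo-1,3-dimethoxybenzene
Conditions: BnBr, K2CO3, DMF, rt
Reagents that add atoms: benzyl bromide, BrCc1ccccc1
Why: Williamson ether synthesis; the phenoxide displaces bromide from the benzylic carbon (SN2), and the aryl bromide is inert under these conditions.

Step 2
Reactants: 3 2,4,6-trimethoxyphenol; 2 2-(benzyloxy)-5-bromo-1,3-dimethoxybenzene
Product: 4 AB benzyl ether 2-(benzyloxy)-1,3-dimethoxy-5-(2,4,6-trimethoxyphenoxy)benzene
Conditions: CuI (monovalent copper, 10 mol %), picolinic acid (20 mol %), K3PO4, DMSO, 100 °C, Ar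
Reagents that add atoms: none
Why: Ullmann-type diaryl ether synthesis; the bromide of 2 lies between two C–H groups, so the only steric demand is on the phenoxide oxygen, which ligated copper tolerates, and oxygen is excluded because the electron-rich phenoxide is easily oxidised.

Step 3
Reactants: 4 AB benzyl ether
Product: 5 AB phenol 2,6-dimethoxy-4-(2,4,6-trimethoxyphenoxy)phenol
Conditions: H2 (1 atm), Pd/C, EtOAc–MeOH, rt
Reagents that add atoms: none
Why: Hydrogenolysis of the benzylic C–O bond on palladium; methyl ethers and diaryl ethers are not cleaved under these conditions.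

Step 4
Reactants: 5 AB phenol; 2 2-(benzyloxy)-5-bromo-1,3-dimethoxybenzene
Product: 6 ABC benzyl ether 2-(benzyloxy)-5-[2,6-dimethoxy-4-(2,4,6-trimethoxyphenoxy)phenoxy]-1,3-dimethoxybenzene
Conditions: CuI (monovalent copper, 10 mol %), picolinic acid (20 mol %), K3PO4, DMSO, 100 °C, Ar
Reagents that add atoms: none
Why: Second Ullmann-type coupling; phenol 5 has the same 2,6-dimethoxy environment as 3 and the electrophile is again the unhindered bromide 2.

Step 5
Reactants: 6 ABC benzyl ether
Product: 7 ABC phenol 4-[2,6-dimethoxy-4-(2,4,6-trimethoxyphenoxy)phenoxy]-2,6-dimethoxyphenol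
Conditions: H2 (1 atm), Pd/C, EtOAc–MeOH, rt
Reagents that add atoms: none
Why: Hydrogenolysis of the single benzyl ether, as in step 3.

Step 6
Reactants: 7 ABC phenol; 2 2-(benzyloxy)-5-bromo-1,3-dimethoxybenzene
Product: 8 ABCD benzyl ether 2-(benzyloxy)-5-{4-[2,6-dimethoxy-4-(2,4,6-trimethoxyphenoxy)phenoxy]-2,6-dimethoxyphenoxy}-1,3-dimethoxybenzene
Conditions: CuI (monovalent copper, 10–20 mol %), picolinic acid (20–40 mol %), K3PO4, DMSO, 100 °C, Ar
Reagents that add atoms: none
Why: Third Ullmann-type coupling; the reacting oxygen of 7 has the same local environment as in steps 2 and 4, and only the size of the phenol has grown.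

Step 7
Reactants: 8 ABCD benzyl ether
Product: 9 ABCD phenol 4-{4-[2,6-dimethoxy-4-(2,4,6-trimethoxyphenoxy)phenoxy]-2,6-dimethoxyphenoxy}-2,6-dimethoxyphenol (ArO–H)
Conditions: H2 (1 atm), Pd/C, EtOAc–MeOH, rt
Reagents that add atoms: none
Why: Hydrogenolysis of the benzyl ether, as in steps 3 and 5.

Step 8
Reactants: 9 ABCD phenol; 10 trichloroethylene
Product: 12 (E)-1,2-dichlorovinyl ether ArO–C(Cl)=CHCl, via dichloroacetylene 11 (not isolated)
Conditions: K2CO3, DMF, 70 °C
Reagents that add atoms: none
Why: Base removes HCl from trichloroethylene to give dichloroacetylene, and the phenoxide adds to it in anti fashion (oxygen and hydrogen trans), which gives the E-configured dichlorovinyl ether; attack on a linear sp carbon is not hindered by the two ortho methoxy groups.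

Step 9
Reactants: 13 methoxyacetyl chloride; 14 ethoxyacetylene
Product: 16 racemic 3-ethoxy-4-methoxycyclobut-2-en-1-one, via methoxyketene 15 (not isolated)
Conditions: 14 (2 equiv), Et3N, Et2O, 0 °C to rt, slow addition of 13
Reagents that add atoms: none
Why: Dehydrochlorination of the acid chloride gives methoxyketene, which undergoes [2+2] cycloaddition with the ynol ether; the nucleophilic unsubstituted alkyne carbon bonds to the ketene carbonyl carbon, placing ethoxy on C3 and methoxy on C4. The C4 stereocentre is formed as a racemate and is lost later.

Step 10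
Reactants: 12 (E)-1,2-dichlorovinyl ether
Product: 19 ethynyl ether ArO–C≡CH, via chloroethynyl ether 17 (not isolated), via lithium aryloxyacetylide 18 (not isolated)
Conditions: n-BuLi (2.2 equiv), THF, −78 to −40 °C; then H2O, −78 °C to rt
Reagents that add atoms: none
Why: The first equivalent of n-BuLi effects dehydrochlorination to the chloroalkynyl ether and the second effects lithium–chlorine exchange; protonation of the acetylide gives the terminal ynol ether. At −78 °C ring lithiation next to methoxy is much slower than these steps, and 19 is used at once.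

Step 11
Reactants: 19 ethynyl ether ArO–C≡CH; 16 racemic 3-ethoxy-4-methoxycyclobut-2-en-1-one
Product: 24 pentamer phenol 5-(ArO)-3-ethoxy-2-methoxyphenol (ring E: C1 hydroxyl; C2 methoxy; C3 ethoxy), via vinylketene 20 (not isolated), via 4-vinylcyclobutenone 21 (not isolated), via dienylketene 22 (not isolated), via cyclohexadienone 23 (not isolated)
Conditions: 16 (2 equiv), toluene (degassed), 80 then 110 °C, sealed tube, Ar
Reagents that add atoms: none
Why: Heating opens 16 by conrotatory four-electron electrocyclic ring opening, the C4 methoxy group turning outward, to give the dialkoxy vinylketene 20. The ketene C=C bond of 20 then adds the ynol ether 19 in a [2+2] cycloaddition that forms C1–C6 and C4–C5 and gives the 4-vinylcyclobutenone 21. A second, reversible four-electron opening gives dienylketene 22; only the isomer with ketene and vinyl groups cis on the central double bond goes on, and ring E closes by thermal disrotatory six-electron electrocyclisation to cyclohexadienone 23, which tautomerises to phenol 24. The closest known reaction type is the Danheiser benzannulation of cyclobutenones with alkoxy- and silyloxyacetylenes, which gives 3-alkoxyphenols with this same orientation. The step needs one selectivity, the regiochemistry of the ketene–alkyne addition. The polarisation of the ynol ether secures it: oxygen donation makes the unsubstituted carbon nucleophilic, so that carbon bonds to the electrophilic ketene carbonyl carbon and the aryloxy group ends meta to the new hydroxyl, between two C–H groups. No stereocentre survives, since C4 of 16 and the sp3 carbon of 23 both become aromatic carbons. Unlike alkyl ynol ethers, the aryl ynol ether has no path for thermal loss of an alkene, so it tolerates the heating, and the methyl ethers and diaryl ethers are inert.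

Step 12
Reactants: 24 pentamer phenol
Product: 25 target 5-{4-[4-[2,6-dihydroxy-4-(2,4,6-trihydroxyphenoxy)phenoxy]-2,6-dihydroxyphenoxy]-2,6-dihydroxyphenoxy}benzene-1,2,3-triol
Conditions: BBr3 (about 3 equiv per ether group), CH2Cl2, −78 °C to rt, Ar; then H2O, 0 °C; isolation under Ar
Reagents that add atoms: none
Why: Lewis-acid ether cleavage; BBr3 binds each alkyl aryl ether oxygen and bromide attacks the methyl or ethyl carbon (SN2), while the diaryl ether C(sp2)–O bonds offer no such carbon; hydrolysis of the aryl borates frees all twelve phenols.

## Compound list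

1 | 4-bromo-2,6-dimethoxyphenol | COc1cc(Br)cc(OC)c1O | starting material
2 | 2-(benzyloxy)-5-bromo-1,3-dimethoxybenzene | COc1cc(Br)cc(OC)c1OCc1ccccc1 | intermediate
3 | 2,4,6-trimethoxyphenol | COc1cc(OC)c(O)c(OC)c1 | starting material
4 | AB benzyl ether, 2-(benzyloxy)-1,3-dimethoxy-5-(2,4,6-trimethoxyphenoxy)benzene | COc1cc(OC)c(Oc2cc(OC)c(OCc3ccccc3)c(OC)c2)c(OC)c1 | intermediate
5 | AB phenol, 2,6-dimethoxy-4-(2,4,6-trimethoxyphenoxy)phenol | COc1cc(OC)c(Oc2cc(OC)c(O)c(OC)c2)c(OC)c1 | intermediate
6 | ABC benzyl ether, 2-(benzyloxy)-5-[2,6-dimethoxy-4-(2,4,6-trimethoxyphenoxy)phenoxy]-1,3-dimethoxybenzene | COc1cc(OC)c(Oc2cc(OC)c(Oc3cc(OC)c(OCc4ccccc4)c(OC)c3)c(OC)c2)c(OC)c1 | intermediate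
7 | ABC phenol, 4-[2,6-dimethoxy-4-(2,4,6-trimethoxyphenoxy)phenoxy]-2,6-dimethoxyphenol | COc1cc(OC)c(Oc2cc(OC)c(Oc3cc(OC)c(O)c(OC)c3)c(OC)c2)c(OC)c1 | intermediate
8 | ABCD benzyl ether, 2-(benzyloxy)-5-{4-[2,6-dimethoxy-4-(2,4,6-trimethoxyphenoxy)phenoxy]-2,6-dimethoxyphenoxy}-1,3-dimethoxybenzene | COc1cc(OC)c(Oc2cc(OC)c(Oc3cc(OC)c(Oc4cc(OC)c(OCc5ccccc5)c(OC)c4)c(OC)c3)c(OC)c2)c(OC)c1 | intermediate
9 | ABCD phenol (ArO–H), 4-{4-[2,6-dimethoxy-4-(2,4,6-trimethoxyphenoxy)phenoxy]-2,6-dimethoxyphenoxy}-2,6-dimethoxyphenol | COc1cc(OC)c(Oc2cc(OC)c(Oc3cc(OC)c(Oc4cc(OC)c(O)c(OC)c4)c(OC)c3)c(OC)c2)c(OC)c1 | intermediate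
10 | trichloroethylene | ClC=C(Cl)Cl | starting material
11 | dichloroacetylene | ClC#CCl | intermediate
12 | (E)-1,2-dichlorovinyl ether of 9, ArO–C(Cl)=CHCl (chlorines trans) | Cl/C=C(/Cl)Oc1c(OC)cc(Oc2c(OC)cc(Oc3c(OC)cc(Oc4c(OC)cc(OC)cc4OC)cc3OC)cc2OC)cc1OC | intermediate
13 | methoxyacetyl chloride | COCC(Cl)=O | starting material
14 | ethoxyacetylene | CCOC#C | starting material
15 | methoxyketene | COC=C=O | intermediate
16 | 3-ethoxy-4-methoxycyclobut-2-en-1-one (racemic) | CCOC1=CC(=O)C1OC | intermediate
17 | chloroethynyl ether of 9, ArO–C≡C–Cl | ClC#COc1c(OC)cc(Oc2c(OC)cc(Oc3c(OC)cc(Oc4c(OC)cc(OC)cc4OC)cc3OC)cc2OC)cc1OC | intermediate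
18 | lithium aryloxyacetylide, ArO–C≡C–Li | [Li]C#COc1c(OC)cc(Oc2c(OC)cc(Oc3c(OC)cc(Oc4c(OC)cc(OC)cc4OC)cc3OC)cc2OC)cc1OC | intermediate
19 | ethynyl ether of 9, ArO–C≡CH | C#COc1c(OC)cc(Oc2c(OC)cc(Oc3c(OC)cc(Oc4c(OC)cc(OC)cc4OC)cc3OC)cc2OC)cc1OC | intermediate
20 | vinylketene, 3-ethoxy-4-methoxybuta-1,3-dien-1-one (methoxy trans to the ketene carbon, as expected from outward rotation) | O=C=C/C(OCC)=C/OC | intermediate
21 | 4-vinylcyclobutenone, 3-(ArO)-4-(1-ethoxy-2-methoxyvinyl)cyclobut-2-en-1-one (racemic) | O=C1C=C(Oc2c(OC)cc(Oc3c(OC)cc(Oc4c(OC)cc(Oc5c(OC)cc(OC)cc5OC)cc4OC)cc3OC)cc2OC)C1/C(OCC)=C/OC | intermediate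
22 | dienylketene, 3-(ArO)-5-ethoxy-6-methoxyhexa-1,3,5-trien-1-one (ketene and vinyl groups cis on the central double bond) | O=C=C/C(Oc1c(OC)cc(Oc2c(OC)cc(Oc3c(OC)cc(Oc4c(OC)cc(OC)cc4OC)cc3OC)cc2OC)cc1OC)=C\C(OCC)=C\OC | intermediate
23 | cyclohexadienone, 3-(ArO)-5-ethoxy-6-methoxycyclohexa-2,4-dien-1-one (racemic) | O=C1C=C(Oc2c(OC)cc(Oc3c(OC)cc(Oc4c(OC)cc(Oc5c(OC)cc(OC)cc5OC)cc4OC)cc3OC)cc2OC)C=C(OCC)C1OC | intermediate
24 | pentamer phenol, 5-(ArO)-3-ethoxy-2-methoxyphenol | CCOc1cc(Oc2c(OC)cc(Oc3c(OC)cc(Oc4c(OC)cc(Oc5c(OC)cc(OC)cc5OC)cc4OC)cc3OC)cc2OC)cc(O)c1OC | intermediate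
25 | CNP0308003.0, 5-{4-[4-[2,6-dihydroxy-4-(2,4,6-trihydroxyphenoxy)phenoxy]-2,6-dihydroxyphenoxy]-2,6-dihydroxyphenoxy}benzene-1,2,3-triol | Oc1cc(O)c(Oc2cc(O)c(Oc3cc(O)c(Oc4cc(O)c(Oc5cc(O)c(O)c(O)c5)c(O)c4)c(O)c3)c(O)c2)c(O)c1 | target

## Step count and least certain steps

Total step count: 12. Longest linear sequence: 11 (steps 1 to 8, then 10, 11 and 12); step 9 is a one-step side branch.

**Step 11 (key step).** The most likely failure is that vinylketene 20 is used up faster than it adds to 19. It can dimerise or acylate the product phenol 24. The aryloxy oxygen of 19 shares its lone pair with the arene, so 19 is a weaker nucleophile than an alkyl ynol ether and may oligomerise while it waits. Acylation alone would be reversed by brief treatment of the crude product with K2CO3 in MeOH. Should the cascade itself fail, the fallback sets out from 9. Coupling of 9 with commercial 5-bromo-1,2,3-trimethoxybenzene under the CuI (monovalent copper)/picolinic acid/K3PO4 conditions of steps 2, 4 and 6 would give the dodecamethyl ether of the target F1. BBr3 as in step 12 would then bring the route back at 25.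

**Step 10.** The terminal aryl ynol ether may be lost during isolation by hydration to the aryl acetate on traces of acid or by oligomerisation. A surplus of n-BuLi could also begin to lithiate the rings next to methoxy groups. The fallback sets out from 12. The lithium acetylide 18 is quenched with chlorotrimethylsilane instead of water to give the storable C-silylated ynol ether F2. Heating F2 with 16 as in step 11 should give the ring E phenol carrying trimethylsilyl on C6, F3, because the silicon-bearing alkyne carbon is the one that bonds to the ketene carbonyl carbon. Protodesilylation of this electron-rich aryl silane with CF3CO2H in CH2Cl2 returns to the route at 24.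

**Step 12.** Eleven ether groups must all be cleaved, so incomplete dealkylation is likely to leave partly alkylated material. The free dodecaphenol can also be lost to air oxidation during work-up and chromatography. The fallback sets out from 24. After the BBr3 treatment the crude product is acetylated (Ac2O, pyridine) to the dodecaacetate F4, which is stable to air and can be purified on silica; fractions that still carry alkyl groups are resubmitted. Acid-catalysed methanolysis of F4 (HCl in degassed MeOH, Ar) then returns to the route at 25.

**Step 6.** With the largest hindered phenoxide the C–O coupling may become slow, which gives time for oxidation of the electron-rich phenoxide and for reduction of the C–Br bond of 2. The fallback turns the assembly into a 2 + 2 coupling and sets out from 2, 1 and 5. Bromide 2 is converted by n-BuLi, B(OiPr)3 and aqueous acid into [4-(benzyloxy)-3,5-dimethoxyphenyl]boronic acid F5. Chan–Lam coupling of F5 with bromophenol 1 (Cu(OAc)2, divalent copper, pyridine, 4 Å molecular sieves, CH2Cl2, air, rt) leaves the C–Br bond untouched and gives the CD bromide F6. CuI-catalysed coupling of the smaller AB phenol 5 with F6 then returns to the route at 8, and steps 4 and 5 are bypassed.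

## Further compounds

F1 | step 11 | dodecamethyl ether of the target | COc1cc(OC)c(Oc2cc(OC)c(Oc3cc(OC)c(Oc4cc(OC)c(Oc5cc(OC)c(OC)c(OC)c5)c(OC)c4)c(OC)c3)c(OC)c2)c(OC)c1
F2 | step 10 | trimethylsilylethynyl ether of 9, ArO–C≡C–SiMe3 | C[Si](C)(C)C#COc1c(OC)cc(Oc2c(OC)cc(Oc3c(OC)cc(Oc4c(OC)cc(OC)cc4OC)cc3OC)cc2OC)cc1OC
F3 | step 10 | 3-(ArO)-5-ethoxy-6-methoxy-2-(trimethylsilyl)phenol (24 with trimethylsilyl on C6 of ring E) | CCOc1cc(Oc2c(OC)cc(Oc3c(OC)cc(Oc4c(OC)cc(Oc5c(OC)cc(OC)cc5OC)cc4OC)cc3OC)cc2OC)c([Si](C)(C)C)c(O)c1OC
F4 | step 12 | dodecaacetate of the target | CC(=O)Oc1cc(OC(C)=O)c(Oc2cc(OC(C)=O)c(Oc3cc(OC(C)=O)c(Oc4cc(OC(C)=O)c(Oc5cc(OC(C)=O)c(OC(C)=O)c(OC(C)=O)c5)c(OC(C)=O)c4)c(OC(C)=O)c3)c(OC(C)=O)c2)c(OC(C)=O)c1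
F5 | step 6 | [4-(benzyloxy)-3,5-dimethoxyphenyl]boronic acid | COc1cc(B(O)O)cc(OC)c1OCc1ccccc1
F6 | step 6 | CD bromide, 2-[4-(benzyloxy)-3,5-dimethoxyphenoxy]-5-bromo-1,3-dimethoxybenzene | COc1cc(Br)cc(OC)c1Oc1cc(OC)c(OCc2ccccc2)c(OC)c1
A1 | alternative 1 | tetra-O-benzyl ether of the target (benzyl on the C5 oxygen of ring A and on the three ring E oxygens) | Oc1cc(OCc6ccccc6)cc(O)c1Oc1cc(O)c(Oc2cc(O)c(Oc3cc(O)c(Oc4cc(OCc6ccccc6)c(OCc6ccccc6)c(OCc6ccccc6)c4)c(O)c3)c(O)c2)c(O)c1
A2 | alternative 1 | octa-aldehyde pentamer (formyl on C1 and C3 of rings A to D, benzyl ethers as in A1) | O=Cc1cc(OCc6ccccc6)cc(C=O)c1Oc1cc(C=O)c(Oc2cc(C=O)c(Oc3cc(C=O)c(Oc4cc(OCc6ccccc6)c(OCc6ccccc6)c(OCc6ccccc6)c4)c(C=O)c3)c(C=O)c2)c(C=O)c1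
A3 | alternative 2 | cyclopentadienylruthenium complex (on ring C) of the dodecamethyl ether of the target, hexafluorophosphate | COc1cc(OC)c(Oc2cc(OC)c(Oc3cc(OC)c(Oc4cc(OC)c(Oc5cc(OC)c(OC)c(OC)c5)c(OC)c4)c(OC)c3)c(OC)c2)c(OC)c1.[cH-]1cccc1.[Ru+2].F[P-](F)(F)(F)(F)F
A4 | alternative 2 | cyclopentadienylruthenium complex of 2,5-dichloro-1,3-dimethoxybenzene, hexafluorophosphate | COc1cc(Cl)cc(OC)c1Cl.[cH-]1cccc1.[Ru+2].F[P-](F)(F)(F)(F)F
A5 | alternative 2 | AB phenol, 2,6-dimethoxy-4-(2,4,6-trimethoxyphenoxy)phenol (same compound as 5) | COc1cc(OC)c(Oc2cc(OC)c(O)c(OC)c2)c(OC)c1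
A6 | alternative 2 | DE phenol, 3,5-dimethoxy-4-(3,4,5-trimethoxyphenoxy)phenol | COc1cc(Oc2c(OC)cc(O)cc2OC)cc(OC)c1OC
A7 | alternative 3 | 2-(BCDE tetramer aryloxy)-5,5-dimethoxycyclohexane-1,3-dione | COC1(OC)CC(=O)C(Oc2cc(OC)c(Oc3cc(OC)c(Oc4cc(OC)c(Oc5cc(OC)c(OC)c(OC)c5)c(OC)c4)c(OC)c3)c(OC)c2)C(=O)C1
A8 | alternative 3 | methyl 6-(BCDE tetramer aryloxy)-3,3-dimethoxy-5-oxohexanoate | COC(=O)CC(OC)(OC)CC(=O)COc2cc(OC)c(Oc3cc(OC)c(Oc4cc(OC)c(Oc5cc(OC)c(OC)c(OC)c5)c(OC)c4)c(OC)c3)c(OC)c2
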